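## Retrosynthetic overview

1. Chain numbered C1 (ester carbon) to C16 (propyl end). Both 3,6-dihydro-1,2-dioxine rings are closed last by one double ring-closing metathesis of the acyclic bis-peroxide 23: ring A first (two vinyl groups), ring B second (propenyl plus ketal vinyl). The ketal carbon C6 is then sorted by acid/MeOH equilibration.
2. Ring A C–O bonds come from two iridium-catalysed enantioselective allylic peroxidations: C13–O on hexenyl carbonate 4 (giving hydroperoxide 6), and C10–O as the fragment-joining coupling of 6 with allylic carbonate 22.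
3. Ring B: the peroxyketal C6–O bond comes from acid-catalysed addition of hydroperoxide 11 to the 1-alkyl-1-methoxyallene 21. C3 of 11 is set by amine-catalysed β-peroxidation of sorbaldehyde.
4. Linker 21 is built from 5-chloropent-1-yne, formaldehyde and methoxyallene. Every O–O unit is delivered by 2-hydroperoxy-2-methoxypropane 2.

Assumption: L is (Ra,R,R)-O,O′-(1,1′-binaphthalene-2,2′-diyl) N,N-bis(1-phenylethyl)phosphoramidite and ent-L its mirror image; L is taken to give the (S)-peroxide in step 3 and ent-L the (R)-peroxide in step 15 (sense carried over from this catalyst's O-allylations of n-alkyl carbonates), and the two ligands are exchanged if the first run of step 3 shows the opposite.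

## Route

Step 1
Reactants: 1 2,3-dimethylbut-2-ene
Product: 2 2-hydroperoxy-2-methoxypropane
Conditions: O3, MeOH/CH2Cl2 (1:4), −78 °C; N2 purge; kept as a titrated CH2Cl2 solution
Reagents that add atoms: ozone, [O-][O+]=O; methanol, CO
Why: Ozonolysis (Criegee cleavage) of the symmetrical alkene gives acetone and acetone O-oxide, which methanol traps as the hydroperoxy ketal; no stereocentre.

Step 2
Reactants: 3 (2E)-hex-2-en-1-ol
Product: 4 (2E)-hex-2-en-1-yl methyl carbonate
Conditions: ClCO2Me, pyridine, CH2Cl2, 0 °C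
Reagents that add atoms: methyl chloroformate, COC(=O)Cl
Why: Plain O-acylation of a primary allylic alcohol; the E alkene is untouched.

Step 3
Reactants: 4 (2E)-hex-2-en-1-yl methyl carbonate; 2 2-hydroperoxy-2-methoxypropane
Product: 5 (3S)-3-[(2-methoxypropan-2-yl)peroxy]hex-1-ene
Conditions: [Ir(dbcot)Cl]2 (2 mol%), L (4 mol%), TBD (1,5,7-triazabicyclo[4.4.0]dec-5-ene, 8 mol%), 2 (1.5 equiv), THF, 0 → 23 °C
Reagents that add atoms: none
Why: Proposed new method: iridium-catalysed enantioselective allylic peroxidation — the cyclometalated iridium–phosphoramidite complex ionizes the linear carbonate to an allyl complex of trivalent iridium with loss of CO2 and methoxide, the methoxide deprotonates the hydroperoxide (pKa about 12.5), and the peroxide anion, an α-effect O-nucleophile, attacks the substituted allyl terminus from outside the metal, so the branched peroxide forms and the ligand-defined allyl face sets C3 as (S); the closest known reactions are iridium-catalysed allylic etherifications with alkoxides, phenoxides and silanolates and the O-allylation of oximes and N-hydroxy compounds, and the oxidizable phosphorus is protected by coordination in the air-stable dbcot iridacycle.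

Step 4
Reactants: 5 (3S)-3-[(2-methoxypropan-2-yl)peroxy]hex-1-ene
Product: 6 (3S)-3-hydroperoxyhex-1-ene
Conditions: AcOH/THF/H2O (4:2:1), 23 °C; kept cold in solution (trace BHT) and used at once
Reagents that add atoms: none
Why: Acid hydrolysis of the acyclic peroxyketal (deprotection) releases the hydroperoxide without breaking the C3–O bond, so (S) is kept.

Step 5
Reactants: 7 (2E,4E)-hexa-2,4-dienal; 2 2-hydroperoxy-2-methoxypropane
Product: 8 (3R,4E)-3-[(2-methoxypropan-2-yl)peroxy]hex-4-enal
Conditions: (R)-2-{bis[3,5-bis(trifluoromethyl)phenyl](trimethylsilyloxy)methyl}pyrrolidine (10 mol%), PhCO2H (10 mol%), 2 (2 equiv), toluene, −20 °C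
Reagents that add atoms: none
Why: Iminium-catalysed asymmetric oxa-Michael addition (β-peroxidation of an enal): the hydroperoxide adds to C3 of the E-iminium ion on the face left open by the diaryl(silyloxy)methyl group of the (R)-catalyst, giving (3R); C3 has the larger LUMO coefficient and C5 is methyl-substituted, and benzoic acid at −20 °C protonates the enamine before it can close to an epoxide.

Step 6
Reactants: 8 (3R,4E)-3-[(2-methoxypropan-2-yl)peroxy]hex-4-enal
Product: 9 (3R,4E)-3-[(2-methoxypropan-2-yl)peroxy]hex-4-enoic acid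
Conditions: NaClO2, NaH2PO4, 2-methylbut-2-ene, t-BuOH/H2O, 0 °C
Reagents that add atoms: sodium chlorite, [Na+].[O-]Cl=O
Why: Pinnick oxidation; buffered chlorite oxidizes only the aldehyde and 2-methylbut-2-ene removes HOCl, so the alkene, the peroxide and the β-stereocentre are untouched.

Step 7
Reactants: 9 (3R,4E)-3-[(2-methoxypropan-2-yl)peroxy]hex-4-enoic acid
Product: 10 methyl (3R,4E)-3-[(2-methoxypropan-2-yl)peroxy]hex-4-enoate
Conditions: Me3SiCHN2, MeOH/toluene (1:4), 0 °C
Reagents that add atoms: trimethylsilyldiazomethane, C[Si](C)(C)C=[N+]=[N-]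
Why: Esterification with trimethylsilyldiazomethane under neutral conditions, which avoids base-induced β-elimination of the peroxide.

Step 8
Reactants: 10 methyl (3R,4E)-3-[(2-methoxypropan-2-yl)peroxy]hex-4-enoate
Product: 11 methyl (3R,4E)-3-hydroperoxyhex-4-enoate
Conditions: AcOH/THF/H2O (4:2:1), 23 °C; used at once
Reagents that add atoms: none
Why: Acid hydrolysis of the peroxyketal as in step 4; the C3–O bond is not broken, so (3R) is kept.

Step 9
Reactants: 12 5-chloropent-1-yne
Product: 14 6-chlorohex-2-yn-1-ol, via lithium 5-chloropent-1-yn-1-ide 13 (not isolated)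
Conditions: n-BuLi, THF, −78 °C; (CH2O)n, −78 → 23 °C
Reagents that add atoms: formaldehyde (as paraformaldehyde), C=O
Why: Acetylide addition to formaldehyde (hydroxymethylation); the primary chloride is inert at −78 °C.

Step 10
Reactants: 14 6-chlorohex-2-yn-1-ol
Product: 15 (2E)-6-chlorohex-2-en-1-ol
Conditions: NaAlH2(OCH2CH2OMe)2, THF, 0 → 23 °C; aq. Rochelle salt
Reagents that add atoms: none
Why: Alkoxide-directed trans-hydroalumination of the propargylic alcohol followed by protonolysis gives only the E allylic alcohol; the primary chloride survives at or below 23 °C.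

Step 11
Reactants: 15 (2E)-6-chlorohex-2-en-1-ol
Product: 16 (2E)-6-iodohex-2-en-1-ol
Conditions: NaI, acetone, reflux
Reagents that add atoms: sodium iodide, [Na+].[I-]
Why: Finkelstein halide exchange (SN2), driven by precipitation of NaCl.

Step 12
Reactants: 16 (2E)-6-iodohex-2-en-1-ol; 17 methoxyallene (1-methoxypropa-1,2-diene)
Product: 20 (2E)-7-methoxynona-2,7,8-trien-1-ol, via 1-lithio-1-methoxypropa-1,2-diene 18 (not isolated), via lithium (2E)-6-iodohex-2-en-1-olate 19 (not isolated)
Conditions: 17, n-BuLi, THF, −40 °C (2.3 equiv of 18); then 16, −78 → −20 °C; aq. NaHCO3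
Reagents that add atoms: none
Why: C-alkylation of α-lithiated methoxyallene by a primary iodide (SN2); the first equivalent of 18 only deprotonates the hydroxyl group.

Step 13
Reactants: 20 (2E)-7-methoxynona-2,7,8-trien-1-ol
Product: 21 (2E)-7-methoxynona-2,7,8-trien-1-yl methyl carbonate
Conditions: ClCO2Me, i-Pr2NEt, DMAP (cat.), CH2Cl2, 0 °C
Reagents that add atoms: methyl chloroformate, COC(=O)Cl
Why: O-acylation with a hindered amine base (no pyridinium salt), which spares the acid-sensitive allenyl ether.

Step 14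
Reactants: 21 (2E)-7-methoxynona-2,7,8-trien-1-yl methyl carbonate; 11 methyl (3R,4E)-3-hydroperoxyhex-4-enoate
Product: 22 methyl (3R,4E)-3-({(3RS,7E)-3-methoxy-9-[(methoxycarbonyl)oxy]nona-1,7-dien-3-yl}peroxy)hex-4-enoate (both epimers at the ketal carbon)
Conditions: 11 (1.2 equiv), PPTS (5 mol%), 4 Å MS, CH2Cl2, −20 → 0 °C; Et3N quench; Et3N-washed SiO2
Reagents that add atoms: none
Why: Acid-catalysed addition of a hydroperoxide to an alkoxyallene (peroxyketalization): protonation at the central allene carbon gives the vinyl-substituted oxocarbenium ion, which the hydroperoxide captures at the oxygen-bearing carbon under kinetic control; the ketal carbon forms as both epimers (about 1:1) and is set in step 17.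

Step 15
Reactants: 22 methyl (3R,4E)-3-({(3RS,7E)-3-methoxy-9-[(methoxycarbonyl)oxy]nona-1,7-dien-3-yl}peroxy)hex-4-enoate; 6 (3S)-3-hydroperoxyhex-1-ene
Product: 23 methyl (3R,4E)-3-({(3RS,7R)-7-{[(3S)-hex-1-en-3-yl]peroxy}-3-methoxynona-1,8-dien-3-yl}peroxy)hex-4-enoate
Conditions: [Ir(dbcot)Cl]2 (2 mol%), ent-L (4 mol%), TBD (8 mol%), 6 (1.3 equiv), THF, 0 → 23 °C; stopped at full conversion
Reagents that add atoms: none
Why: Proposed new method: the iridium-catalysed allylic peroxidation of step 3 used as the fragment-joining C–O coupling — only the primary E-allylic carbonate is ionized to the allyl complex of trivalent iridium, the anion of secondary hydroperoxide 6 (generated by the released methoxide, so the medium never exceeds peroxide-anion basicity and the β-peroxy ester and peroxyketal survive) attacks the substituted terminus, and ent-L sets the new centre as (7R) independently of the remote centres; the closest known reactions are iridium-catalysed allylic etherification and oxime O-allylation, and the product peroxide is a poorer leaving group than carbonate, which limits re-ionization.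

Step 16
Reactants: 23 methyl (3R,4E)-3-({(3RS,7R)-7-{[(3S)-hex-1-en-3-yl]peroxy}-3-methoxynona-1,8-dien-3-yl}peroxy)hex-4-enoate
Product: 24 methyl 2-[(3R,6RS)-6-methoxy-6-{3-[(3R,6S)-6-propyl-3,6-dihydro-1,2-dioxin-3-yl]propyl}-3,6-dihydro-1,2-dioxin-3-yl]acetate (both C6 epimers)
Conditions: second-generation Hoveyda–Grubbs catalyst RuCl2(H2IMes)(=CH-C6H4-2-OiPr) (2 × 5 mol%), 1,4-benzoquinone (10 mol%), CH2Cl2 (2 mM), 40 °C, Ar sparge
Reagents that add atoms: none
Why: Double ring-closing olefin metathesis; ruthenium alkylidenes tolerate dialkyl peroxides, the two unhindered vinyl groups close ring A first (six-membered ring preferred over the seven-membered carbocycle), then the ketal vinyl and the propenyl group close ring B; no stereocentre is touched, so cis ring A follows from the (7R) and (3S) centres of 23.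

Step 17
Reactants: 24 methyl 2-[(3R,6RS)-6-methoxy-6-{3-[(3R,6S)-6-propyl-3,6-dihydro-1,2-dioxin-3-yl]propyl}-3,6-dihydro-1,2-dioxin-3-yl]acetate
Product: 25 methyl 2-[(3R,6S)-6-methoxy-6-{3-[(3R,6S)-6-propyl-3,6-dihydro-1,2-dioxin-3-yl]propyl}-3,6-dihydro-1,2-dioxin-3-yl]acetate (CNP0078798.2)
Conditions: SiO2 (0.5% Et3N) separation of the epimers; recovered (6R)-epimer: PPTS (10 mol%), MeOH, 23 °C, then re-separation (two cycles)
Reagents that add atoms: methanol, CO
Why: Acid-catalysed trans-ketalization: reversible ionization of C6–OMe to the cyclic peroxycarbenium ion and recapture of methanol interconverts the two C6 epimers (near 1:1, as for related 3-methoxy-1,2-dioxines), so the separated (6R)-epimer is recycled to the (3R,6S) target while C3 and ring A stay fixed.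

## Compound list

1 | 2,3-dimethylbut-2-ene | CC(C)=C(C)C | starting material
2 | 2-hydroperoxy-2-methoxypropane | COC(C)(C)OO | intermediate
3 | (2E)-hex-2-en-1-ol | CCC/C=C/CO | starting material
4 | (2E)-hex-2-en-1-yl methyl carbonate | CCC/C=C/COC(=O)OC | intermediate
5 | (3S)-3-[(2-methoxypropan-2-yl)peroxy]hex-1-ene | CCC[C@H](OOC(C)(C)OC)C=C | intermediate
6 | (3S)-3-hydroperoxyhex-1-ene | CCC[C@H](OO)C=C | intermediate
7 | (2E,4E)-hexa-2,4-dienal | C/C=C/C=C/C=O | starting material
8 | (3R,4E)-3-[(2-methoxypropan-2-yl)peroxy]hex-4-enal | C/C=C/[C@@H](CC=O)OOC(C)(C)OC | intermediate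
9 | (3R,4E)-3-[(2-methoxypropan-2-yl)peroxy]hex-4-enoic acid | C/C=C/[C@@H](CC(=O)O)OOC(C)(C)OC | intermediate
10 | methyl (3R,4E)-3-[(2-methoxypropan-2-yl)peroxy]hex-4-enoate | C/C=C/[C@@H](CC(=O)OC)OOC(C)(C)OC | intermediate
11 | methyl (3R,4E)-3-hydroperoxyhex-4-enoate | C/C=C/[C@@H](CC(=O)OC)OO | intermediate
12 | 5-chloropent-1-yne | C#CCCCCl | starting material
13 | lithium 5-chloropent-1-yn-1-ide | [Li+].[C-]#CCCCCl | intermediate
14 | 6-chlorohex-2-yn-1-ol | OCC#CCCCCl | intermediate
15 | (2E)-6-chlorohex-2-en-1-ol | OC/C=C/CCCCl | intermediate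
16 | (2E)-6-iodohex-2-en-1-ol | OC/C=C/CCCI | intermediate
17 | methoxyallene (1-methoxypropa-1,2-diene) | COC=C=C | starting material
18 | 1-lithio-1-methoxypropa-1,2-diene | [Li]C(OC)=C=C | intermediate
19 | lithium (2E)-6-iodohex-2-en-1-olate | [Li+].[O-]C/C=C/CCCI | intermediate
20 | (2E)-7-methoxynona-2,7,8-trien-1-ol | OC/C=C/CCCC(OC)=C=C | intermediate
21 | (2E)-7-methoxynona-2,7,8-trien-1-yl methyl carbonate | COC(=O)OC/C=C/CCCC(OC)=C=C | intermediate
22 | methyl (3R,4E)-3-({(3RS,7E)-3-methoxy-9-[(methoxycarbonyl)oxy]nona-1,7-dien-3-yl}peroxy)hex-4-enoate, both ketal epimers | C/C=C/[C@@H](CC(=O)OC)OOC(OC)(CCC/C=C/COC(=O)OC)C=C | intermediate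
23 | methyl (3R,4E)-3-({(3RS,7R)-7-{[(3S)-hex-1-en-3-yl]peroxy}-3-methoxynona-1,8-dien-3-yl}peroxy)hex-4-enoate, both ketal epimers | C/C=C/[C@@H](CC(=O)OC)OOC(OC)(CCC[C@H](C=C)OO[C@@H](CCC)C=C)C=C | intermediate
24 | methyl 2-[(3R,6RS)-6-methoxy-6-{3-[(3R,6S)-6-propyl-3,6-dihydro-1,2-dioxin-3-yl]propyl}-3,6-dihydro-1,2-dioxin-3-yl]acetate, both C6 epimers | CCC[C@H]1C=C[C@@H](CCCC2(OC)C=C[C@@H](CC(=O)OC)OO2)OO1 | intermediate
25 | methyl 2-[(3R,6S)-6-methoxy-6-{3-[(3R,6S)-6-propyl-3,6-dihydro-1,2-dioxin-3-yl]propyl}-3,6-dihydro-1,2-dioxin-3-yl]acetate | CCC[C@H]1C=C[C@@H](CCC[C@@]2(OC)C=C[C@@H](CC(=O)OC)OO2)OO1 | target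

## Step count and risks

Total step count: 17. Longest linear sequence: 9 steps (steps 9 to 17, from 5-chloropent-1-yne), which is 9/17 = 0.53 of the total.

Steps 3 and 15 are the same new reaction. Step 3 is its simplest case and serves as the calibration. If it fails, the fallback for step 15 applies unchanged, because it does not use 6.

Step 15 (the new iridium-catalysed peroxidation on the fully functionalized carbonate). The risks are oxidation of the catalyst by the hydroperoxide, linear product and re-ionization of allylic peroxides. The fallback uses known chemistry only, builds ring A by singlet-oxygen cycloaddition and gives up absolute control of ring A, so at most half of the material is usable. It sets out from 20. Oxidation with MnO2 in CH2Cl2 gives (2E)-7-methoxynona-2,7,8-trienal F1. Julia–Kocienski olefination with 5-(butylsulfonyl)-1-phenyl-1H-tetrazole and KN(SiMe3)2 gives (7E,9E)-3-methoxytrideca-1,2,7,9-tetraene F2. Addition of 11 under the conditions of step 14 gives methyl (3R,4E)-3-{[(7E,9E)-3-methoxytrideca-1,7,9-trien-3-yl]peroxy}hex-4-enoate F3. Photooxygenation (O2, tetraphenylporphyrin, visible light, CH2Cl2, 0 °C) adds singlet oxygen across the E,E-diene in a [4+2] sense to give methyl (3R,4E)-3-({3-methoxy-6-[cis-6-propyl-3,6-dihydro-1,2-dioxin-3-yl]hex-1-en-3-yl}peroxy)hex-4-enoate F4, with cis ring A of either sense. Ring-closing metathesis as in step 16 then closes ring B and gives 24 together with its ring-A diastereomer methyl 2-[(3R)-6-methoxy-6-{3-[(3S,6R)-6-propyl-3,6-dihydro-1,2-dioxin-3-yl]propyl}-3,6-dihydro-1,2-dioxin-3-yl]acetate F5. Preparative HPLC on a chiral phase removes F5, and the route is rejoined at 24.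

Step 5 (amine-catalysed peroxidation of a dienal). The risks are δ- instead of β-attack, epoxide formation and low ee. The fallback switches to the iridium-catalysed peroxidation in the vinyl series and sets out from 2. (E)-3-Iodoprop-2-en-1-ol is coupled with the Reformatsky reagent BrZnCH2CO2Me under Pd(PPh3)4 catalysis (Negishi-type coupling, alkene geometry retained) to methyl (3E)-5-hydroxypent-3-enoate F6. ClCO2Me/pyridine gives methyl (3E)-5-[(methoxycarbonyl)oxy]pent-3-enoate F7. Peroxidation with 2 under the conditions of step 15 (ent-L) gives methyl (3R)-3-[(2-methoxypropan-2-yl)peroxy]pent-4-enoate F8, and AcOH/THF/H2O gives methyl (3R)-3-hydroperoxypent-4-enoate F9. F9 replaces 11 in step 14, giving methyl (3R)-3-({(7E)-3-methoxy-9-[(methoxycarbonyl)oxy]nona-1,7-dien-3-yl}peroxy)pent-4-enoate F10, and in step 15, giving methyl (3R)-3-({(7R)-7-{[(3S)-hex-1-en-3-yl]peroxy}-3-methoxynona-1,8-dien-3-yl}peroxy)pent-4-enoate F11. Double ring-closing metathesis of F11 comes back to the route at 24.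

Step 14 (hydroperoxide addition to the methoxyallene). The risks are conjugate instead of 1,2-addition and acid-lability of the allylic peroxyketal. The fallback replaces the kinetic addition by a two-stage ketal exchange and sets out from 21. Methanol with catalytic PPTS at 0 °C converts the allene into the vinyl ketone dimethyl ketal (2E)-7,7-dimethoxynona-2,8-dien-1-yl methyl carbonate F12. Exchange of one methoxy group for 11 (PPTS, CH2Cl2, 5 Å MS to take up methanol, 0 °C) returns to the route at 22.

Further compounds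
F1 | step 15 | (2E)-7-methoxynona-2,7,8-trienal | O=C/C=C/CCCC(OC)=C=C
F2 | step 15 | (7E,9E)-3-methoxytrideca-1,2,7,9-tetraene | CCC/C=C/C=C/CCCC(OC)=C=C
F3 | step 15 | methyl (3R,4E)-3-{[(7E,9E)-3-methoxytrideca-1,7,9-trien-3-yl]peroxy}hex-4-enoate, both ketal epimers | C/C=C/[C@@H](CC(=O)OC)OOC(OC)(CCC/C=C/C=C/CCC)C=C
F4 | step 15 | methyl (3R,4E)-3-({3-methoxy-6-[cis-6-propyl-3,6-dihydro-1,2-dioxin-3-yl]hex-1-en-3-yl}peroxy)hex-4-enoate, shown with (3R,6S) ring A, formed together with the (3S,6R) form | C/C=C/[C@@H](CC(=O)OC)OOC(OC)(CCC[C@@H]1C=C[C@H](CCC)OO1)C=C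
F5 | step 15 | methyl 2-[(3R)-6-methoxy-6-{3-[(3S,6R)-6-propyl-3,6-dihydro-1,2-dioxin-3-yl]propyl}-3,6-dihydro-1,2-dioxin-3-yl]acetate | CCC[C@@H]1C=C[C@H](CCCC2(OC)C=C[C@@H](CC(=O)OC)OO2)OO1
F6 | step 5 | methyl (3E)-5-hydroxypent-3-enoate | OC/C=C/CC(=O)OC
F7 | step 5 | methyl (3E)-5-[(methoxycarbonyl)oxy]pent-3-enoate | COC(=O)OC/C=C/CC(=O)OC
F8 | step 5 | methyl (3R)-3-[(2-methoxypropan-2-yl)peroxy]pent-4-enoate | C=C[C@@H](CC(=O)OC)OOC(C)(C)OC
F9 | step 5 | methyl (3R)-3-hydroperoxypent-4-enoate | C=C[C@@H](CC(=O)OC)OO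
F10 | step 5 | methyl (3R)-3-({(7E)-3-methoxy-9-[(methoxycarbonyl)oxy]nona-1,7-dien-3-yl}peroxy)pent-4-enoate, both ketal epimers | C=C[C@@H](CC(=O)OC)OOC(OC)(CCC/C=C/COC(=O)OC)C=C
F11 | step 5 | methyl (3R)-3-({(7R)-7-{[(3S)-hex-1-en-3-yl]peroxy}-3-methoxynona-1,8-dien-3-yl}peroxy)pent-4-enoate, both ketal epimers | C=C[C@@H](CC(=O)OC)OOC(OC)(CCC[C@H](C=C)OO[C@@H](CCC)C=C)C=C
F12 | step 14 | (2E)-7,7-dimethoxynona-2,8-dien-1-yl methyl carbonate | COC(=O)OC/C=C/CCCC(OC)(OC)C=C
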